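## Retrosynthetic overview

1. The target is read as the 5E-ylidene (side chain cis to C4–OH), 2′S, 6′E, 9′E. The furan is bought; the tetronic acid is the only ring made and is closed last (Dieckmann, C3–C4).
2. Key disconnection: the enol-lactone C5–O1 bond, made from an ynoate and propanoic acid by a proposed Rh-catalysed cis-hydroacyloxylation that places oxygen on C5 and fixes the E geometry.
3. Ynoate ⇐ α-methyl aldehyde (Ohira–Bestmann, then ClCO2Me) ⇐ primary alcohol.
4. (E,E)-skipped diene ⇐ Zr-catalysed methylalumination of 3-(pent-4-ynyl)furan and Pd allyl–alkenyl coupling with a C10 allylic acetate.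
5. C10 piece with the (S)-methyl centre ⇐ geranyl acetate (SeO2 oxidation, Ru–BINAP hydrogenation); furyl alkyne ⇐ 3-bromofuran, 1-chloro-3-iodopropane, lithium acetylide.

Assumption: Ru–(S)-BINAP attacks the (E)-2-methylallylic alcohol 2 on the same face as it does geraniol, which gives the 7S alcohol; if the sense is opposite, the (R)-ligand is used and nothing else changes.

## Route

Step 1
Reactants: 1 (2E)-3,7-dimethylocta-2,6-dien-1-yl acetate (geranyl acetate)
Product: 2 (2E,6E)-8-hydroxy-3,7-dimethylocta-2,6-dien-1-yl acetate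
Conditions: SeO2 (0.3 equiv), t-BuOOH (3 equiv), salicylic acid (0.1 equiv), CH2Cl2, rt
Reagents that add atoms: tert-butyl hydroperoxide, CC(C)(C)OO (oxygen source, relayed by catalytic selenium dioxide, O=[Se]=O)
Why: Sharpless SeO2/TBHP allylic oxidation (ene, then [2,3]-shift) attacks the (E)-methyl of the distal, more electron-rich trisubstituted alkene; the C2=C3 alkene is deactivated by the allylic acetate.

Step 2
Reactants: 2 (2E,6E)-8-hydroxy-3,7-dimethylocta-2,6-dien-1-yl acetate
Product: 3 (2E,7S)-8-hydroxy-3,7-dimethyloct-2-en-1-yl acetate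
Conditions: H2 (50 atm), Ru(OAc)2[(S)-BINAP] (1 mol %), MeOH, 25 °C
Reagents that add atoms: none
Why: Noyori hydroxyl-directed asymmetric hydrogenation reduces only the allylic-alcohol alkene (the remote C2=C3 alkene and the acetate do not bind Ru), and the chiral catalyst sets the 7S methyl centre by face-selective H2 delivery.

Step 3
Reactants: 4 3-bromofuran; 5 1-chloro-3-iodopropane
Product: 7 3-(3-chloropropyl)furan, via furan-3-yllithium 6 (not isolated)
Conditions: n-BuLi (1.05 equiv), THF, −78 °C; then 5 (1.2 equiv), HMPA (2 equiv), −78 → −30 °C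
Reagents that add atoms: none
Why: Br/Li exchange gives 3-furyllithium, which keeps its position below −40 °C, and SN2 alkylation takes place at the C–I end in preference to C–Cl.

Step 4
Reactants: 7 3-(3-chloropropyl)furan
Product: 8 3-(pent-4-yn-1-yl)furan
Conditions: HC≡CLi·ethylenediamine (1.5 equiv), NaI (10 mol %), DMSO, rt
Reagents that add atoms: lithium acetylide ethylenediamine complex, [Li+].[C-]#C.NCCN
Why: SN2 alkynylation of a primary chloride by lithium acetylide in DMSO, with in-situ Finkelstein activation.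

Step 5
Reactants: 8 3-(pent-4-yn-1-yl)furan; 3 (2E,7S)-8-hydroxy-3,7-dimethyloct-2-en-1-yl acetate
Product: 10 (2S,6E,9E)-13-(furan-3-yl)-2,6,10-trimethyltrideca-6,9-dien-1-ol, via E-alkenyldimethylalane 9 (not isolated)
Conditions: 8 (1.3 equiv), Me3Al (2.6 equiv), Cp2ZrCl2 (0.25 equiv), CH2Cl2, 0 °C → rt; then 3 (1.0 equiv), Pd(PPh3)4 (5 mol %), THF, rt; aq. HCl work-up
Reagents that add atoms: trimethylaluminium, C[Al](C)C
Why: Negishi Zr-catalysed syn-methylalumination gives the (E)-alkenylalane, and Negishi Pd-catalysed allyl–alkenyl coupling joins it to the primary terminus of the allylic acetate with retention of both alkene geometries; the free OH travels as its aluminium alkoxide and the stereocentre is untouched.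

Step 6
Reactants: 10 (2S,6E,9E)-13-(furan-3-yl)-2,6,10-trimethyltrideca-6,9-dien-1-ol
Product: 11 (2S,6E,9E)-13-(furan-3-yl)-2,6,10-trimethyltrideca-6,9-dienal
Conditions: Dess–Martin periodinane (1.3 equiv), pyridine (3 equiv), CH2Cl2, 0 °C → rt; used at once
Reagents that add atoms: none
Why: Buffered Dess–Martin oxidation gives the α-methyl aldehyde without epimerisation and leaves the furan and the skipped diene alone.

Step 7
Reactants: 11 (2S,6E,9E)-13-(furan-3-yl)-2,6,10-trimethyltrideca-6,9-dienal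
Product: 12 3-[(4E,7E,12S)-4,8,12-trimethyltetradeca-4,7-dien-13-yn-1-yl]furan
Conditions: Ohira–Bestmann reagent (1.4 equiv), K2CO3 (2 equiv), MeOH, 0 °C → rt
Reagents that add atoms: dimethyl (1-diazo-2-oxopropyl)phosphonate, CC(=O)C(=[N+]=[N-])P(=O)(OC)OC
Why: Seyferth–Gilbert homologation in the Ohira–Bestmann form (alkylidene carbene, 1,2-H shift) under carbonate base mild enough to keep the α-stereocentre.

Step 8
Reactants: 12 3-[(4E,7E,12S)-4,8,12-trimethyltetradeca-4,7-dien-13-yn-1-yl]furan
Product: 14 methyl (4S,8E,11E)-15-(furan-3-yl)-4,8,12-trimethylpentadeca-8,11-dien-2-ynoate, via lithium acetylide 13 (not isolated)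
Conditions: n-BuLi (1.05 equiv), THF, −78 °C; then ClCO2Me (1.5 equiv), −78 → 0 °C
Reagents that add atoms: methyl chloroformate, COC(=O)Cl
Why: Selective deprotonation of the terminal alkyne and C-acylation of the acetylide with a chloroformate (standard ynoate synthesis); the propargylic centre is not touched at −78 °C.

Step 9
Reactants: 14 methyl (4S,8E,11E)-15-(furan-3-yl)-4,8,12-trimethylpentadeca-8,11-dien-2-ynoate; 15 propanoic acid
Product: 16 methyl (2E,4S,8E,11E)-15-(furan-3-yl)-4,8,12-trimethyl-2-(propanoyloxy)pentadeca-2,8,11-trienoate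
Conditions: [Rh(cod)Cl]2 (2.5 mol %), DPEphos (5.5 mol %), 15 (3 equiv), ClCH2CH2Cl, 50 °C
Reagents that add atoms: none
Why: Proposed new method: Rh(I)/wide-bite-angle bisphosphine adds the O–H bond of propanoic acid oxidatively to give H–Rh(III)–O2CEt, the polarised ynoate inserts syn into Rh–H with hydride going to the electrophilic β-carbon (C3) and Rh to the α-carbon (C2), and C(sp2)–O reductive elimination then forms the C2–O bond with H and O cis, which is the E enol ester (chain cis to CO2Me) and the future C5–O1 bond of the lactone; the C4–H is never β to Rh, so no allene or π-allyl path can reach the stereocentre; this α-selective cis-hydroacyloxylation of a γ-branched 2-ynoate has not been shown, and the closest known reaction types are Rh/DPEphos, Ru and Pd hydro-oxycarbonylation of unactivated alkynes, α-selective syn-hydrometalation of ynoates (Pd/Bu3SnH), and C(vinyl)–O reductive elimination from Rh(III) carboxylates in isocoumarin and pyrone annulations.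

Step 10
Reactants: 16 methyl (2E,4S,8E,11E)-15-(furan-3-yl)-4,8,12-trimethyl-2-(propanoyloxy)pentadeca-2,8,11-trienoate
Product: 18 (5E)-5-[(2S,6E,9E)-13-(furan-3-yl)-2,6,10-trimethyltrideca-6,9-dien-1-ylidene]-4-hydroxy-3-methylfuran-2(5H)-one, via lithium tetronate 17 (not isolated)
Conditions: LiHMDS (2.3 equiv), THF, −78 → −30 °C; then 1 M HCl, 0 °C
Reagents that add atoms: none
Why: Dieckmann condensation of the propanoate enolate onto the neighbouring methyl ester (5-exo-trig, as in pulvinone syntheses from α-acyloxyacrylates) closes the tetronic acid, driven by formation of the stable tetronate anion; the enol-ester C=C is a spectator, so its E geometry becomes the 5E ylidene and C2′ is not involved.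

## Compound list

1 | (2E)-3,7-dimethylocta-2,6-dien-1-yl acetate (geranyl acetate) | CC(=O)OC/C=C(\C)CCC=C(C)C | starting material
2 | (2E,6E)-8-hydroxy-3,7-dimethylocta-2,6-dien-1-yl acetate | CC(=O)OC/C=C(\C)CC/C=C(\C)CO | intermediate
3 | (2E,7S)-8-hydroxy-3,7-dimethyloct-2-en-1-yl acetate | OC[C@@H](C)CCC/C(C)=C/COC(C)=O | intermediate
4 | 3-bromofuran | Brc1ccoc1 | starting material
5 | 1-chloro-3-iodopropane | ClCCCI | starting material
6 | furan-3-yllithium | [Li]c1ccoc1 | intermediate
7 | 3-(3-chloropropyl)furan | ClCCCc1ccoc1 | intermediate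
8 | 3-(pent-4-yn-1-yl)furan | C#CCCCc1ccoc1 | intermediate
9 | [(1E)-5-(furan-3-yl)-2-methylpent-1-en-1-yl]dimethylalumane (E-alkenyldimethylalane) | C[Al](C)/C=C(\C)CCCc1ccoc1 | intermediate
10 | (2S,6E,9E)-13-(furan-3-yl)-2,6,10-trimethyltrideca-6,9-dien-1-ol | OC[C@@H](C)CCC/C(C)=C/C/C=C(\C)CCCc1ccoc1 | intermediate
11 | (2S,6E,9E)-13-(furan-3-yl)-2,6,10-trimethyltrideca-6,9-dienal | O=C[C@@H](C)CCC/C(C)=C/C/C=C(\C)CCCc1ccoc1 | intermediate
12 | 3-[(4E,7E,12S)-4,8,12-trimethyltetradeca-4,7-dien-13-yn-1-yl]furan | C#C[C@@H](C)CCC/C(C)=C/C/C=C(\C)CCCc1ccoc1 | intermediate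
13 | [(3S,7E,10E)-14-(furan-3-yl)-3,7,11-trimethyltetradeca-7,10-dien-1-yn-1-yl]lithium (lithium acetylide) | [Li]C#C[C@@H](C)CCC/C(C)=C/C/C=C(\C)CCCc1ccoc1 | intermediate
14 | methyl (4S,8E,11E)-15-(furan-3-yl)-4,8,12-trimethylpentadeca-8,11-dien-2-ynoate | COC(=O)C#C[C@@H](C)CCC/C(C)=C/C/C=C(\C)CCCc1ccoc1 | intermediate
15 | propanoic acid | CCC(=O)O | starting material
16 | methyl (2E,4S,8E,11E)-15-(furan-3-yl)-4,8,12-trimethyl-2-(propanoyloxy)pentadeca-2,8,11-trienoate | CCC(=O)O/C(=C/[C@@H](C)CCC/C(C)=C/C/C=C(\C)CCCc1ccoc1)C(=O)OC | intermediate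
17 | lithium (5E)-5-[(2S,6E,9E)-13-(furan-3-yl)-2,6,10-trimethyltrideca-6,9-dien-1-ylidene]-3-methyl-2-oxo-2,5-dihydrofuran-4-olate (lithium tetronate) | CC1=C([O-])/C(=C\[C@@H](C)CCC/C(C)=C/C/C=C(\C)CCCc2ccoc2)OC1=O.[Li+] | intermediate
18 | (5E)-5-[(2S,6E,9E)-13-(furan-3-yl)-2,6,10-trimethyltrideca-6,9-dien-1-ylidene]-4-hydroxy-3-methylfuran-2(5H)-one | CC1=C(O)/C(=C\[C@@H](C)CCC/C(C)=C/C/C=C(\C)CCCc2ccoc2)OC1=O | target

## Step count and risks

Total step count: 10. Longest linear sequence: 8 steps (steps 1, 2, 5, 6, 7, 8, 9, 10; from 1 to 18).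

**Step 9 (the proposed Rh-catalysed cis-hydroacyloxylation).** It can fail by wrong regiochemistry (β-acyloxy product), by lack of turnover if C–O reductive elimination is slow, or by Rh–H isomerising the E enol ester or the 1,4-diene. The fallback uses known chemistry, sets out from 14 and comes back at 16. Pd(PPh3)4-catalysed syn-hydrostannation of 14 with Bu3SnH (THF, 0 °C) puts tin on the α-carbon and gives methyl (2E,4S,8E,11E)-15-(furan-3-yl)-4,8,12-trimethyl-2-(tributylstannyl)pentadeca-2,8,11-trienoate F1. Iododestannylation with retention (I2, CH2Cl2, 0 °C) gives methyl (2E,4S,8E,11E)-15-(furan-3-yl)-2-iodo-4,8,12-trimethylpentadeca-2,8,11-trienoate F2. Copper-catalysed O-vinylation of propanoic acid 15 (CuI, 1,10-phenanthroline, Cs2CO3, toluene, 80 °C) then replaces iodide by propanoate with retention and gives 16.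

**Step 10 (Dieckmann closure).** It can fail by ketene loss from the enol-ester enolate, by γ-deprotonation at C4 (epimerisation), or by E to Z drift during acidic work-up. The fallback sets out from 11 and comes back at 18, bypassing 12 to 17. O-Methylation of commercial 3-methyltetronic acid (Me2SO4, K2CO3, acetone) gives 4-methoxy-3-methylfuran-2(5H)-one F3. Its C5-lithio derivative (LDA, THF, −78 °C) adds to 11 and gives 5-[(2S,6E,9E)-13-(furan-3-yl)-1-hydroxy-2,6,10-trimethyltrideca-6,9-dien-1-yl]-4-methoxy-3-methylfuran-2(5H)-one F4 as separable carbinol diastereomers. Stereospecific anti-elimination of the appropriate diastereomer (PPh3, DEAD, THF) gives (5E)-5-[(2S,6E,9E)-13-(furan-3-yl)-2,6,10-trimethyltrideca-6,9-dien-1-ylidene]-4-methoxy-3-methylfuran-2(5H)-one F5. Demethylation with lithium propanethiolate (HMPA, rt) gives 18.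

**Step 2 (asymmetric hydrogenation).** It can fail by insufficient ee on a 2-methyl-substituted allylic alcohol or by isomerisation of the allylic alcohol to the aldehyde. The fallback sets out from 2 and comes back at 3, and moves the hydrogenation to the better-precedented unsaturated-acid class. Oxidation of 2 (TEMPO, PhI(OAc)2, MeCN–H2O) gives (2E,6E)-8-(acetyloxy)-2,6-dimethylocta-2,6-dienoic acid F6. Carboxylate-directed hydrogenation (Ru(OAc)2(H8-BINAP), H2, MeOH) gives (2S,6E)-8-(acetyloxy)-2,6-dimethyloct-6-enoic acid F7. Chemoselective reduction of the acid (BH3·SMe2, THF, −10 °C) gives 3.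

## Further compounds

F1 | step 9 | methyl (2E,4S,8E,11E)-15-(furan-3-yl)-4,8,12-trimethyl-2-(tributylstannyl)pentadeca-2,8,11-trienoate | CCCC[Sn](CCCC)(CCCC)/C(=C/[C@@H](C)CCC/C(C)=C/C/C=C(\C)CCCc1ccoc1)C(=O)OC
F2 | step 9 | methyl (2E,4S,8E,11E)-15-(furan-3-yl)-2-iodo-4,8,12-trimethylpentadeca-2,8,11-trienoate | I/C(=C/[C@@H](C)CCC/C(C)=C/C/C=C(\C)CCCc1ccoc1)C(=O)OC
F3 | step 10 | 4-methoxy-3-methylfuran-2(5H)-one | COC1=C(C)C(=O)OC1
F4 | step 10 | 5-[(2S,6E,9E)-13-(furan-3-yl)-1-hydroxy-2,6,10-trimethyltrideca-6,9-dien-1-yl]-4-methoxy-3-methylfuran-2(5H)-one (diastereomers at C5 and C1′) | COC1=C(C)C(=O)OC1C(O)[C@@H](C)CCC/C(C)=C/C/C=C(\C)CCCc2ccoc2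
F5 | step 10 | (5E)-5-[(2S,6E,9E)-13-(furan-3-yl)-2,6,10-trimethyltrideca-6,9-dien-1-ylidene]-4-methoxy-3-methylfuran-2(5H)-one | CC1=C(OC)/C(=C\[C@@H](C)CCC/C(C)=C/C/C=C(\C)CCCc2ccoc2)OC1=O
F6 | step 2 | (2E,6E)-8-(acetyloxy)-2,6-dimethylocta-2,6-dienoic acid | CC(=O)OC/C=C(\C)CC/C=C(\C)C(=O)O
F7 | step 2 | (2S,6E)-8-(acetyloxy)-2,6-dimethyloct-6-enoic acid | OC(=O)[C@@H](C)CCC/C(C)=C/COC(C)=O
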